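The earlier runs and the new flask stem from a simulated flask with constants of no real substance, and the scatter is random.

Take the two earlier runs and ask what stays put when the charge changes.

| flask | starting material | remark | time |
|---|---|---|---|
| birch | 27 mM | run made earlier |  |
| elm | 42 mM | run made earlier |  |
| flask | 19 mM |  | 12 min |

| run | time / min | ring / % | starting material / % |
|---|---|---|---|
| birch | 3.00 | 15.5 | 49.3 |
| birch | 4.00 | 18.3 | 42.1 |
| birch | 6.00 | 23.8 | 31.6 |
| birch | 8.00 | 27.5 | 24.3 |
| birch | 12.0 | 33.5 | 16.3 |
| elm | 3.00 | 13.6 | 41.3 |
| elm | 4.00 | 15.9 | 33.5 |
| elm | 6.00 | 20.3 | 24.0 |
| elm | 8.00 | 23.7 | 18.5 |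
| elm | 12.0 | 28.3 | 12.9 |

(standard deviation of a reading: 0.3 percentage points)

- the analysis behind the earlier runs scatters by 0.3 percentage points, standard deviation
- a reading or a percentage of ring counts all its forms, free or not

- time up to 12 min at which ring stands highest
- the amount of ring, in percent of the starting material charged, at that time

**Ring constant.** Ring gained from 8.00 min to 12.0 min, divided by the elapsed time and by the logarithmic mean of starting material over that stretch, reads 0.0749 /min in birch and 0.0740 /min in elm. The mean, 0.0745 /min, is the ring constant: ring made per minute per unit of starting material present, a first-order constant.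

**The charge.** Going from elm to birch lifted ring at 12.0 min from 28.3% to 33.5%, while the constant held and more starting material stayed, 16.3% against 12.9%. A straight line through both, carried to 19 mM, is the reckoning here: 36.3%.

**The time.** Ring made in proportion to starting material keeps rising while starting material stands, and birch still gained 6 percentage points over its last stretch, so the highest ring is expected at the limit, 12 min.

**The forecast.** It says 38% at 12 min, above the straight line, holding that “ring formation looks first order”.

**Flask result.** The flask gives 37.5% of ring at 12.0 min, crystals counted in.

    2 starting material ⇌ open dimer (K = 620 /M, k = 0.0720 /M/s)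
    starting material → ring (k = 0.00120 /s)
    crystals ⇌ ring, rate k3*(cs3 - [ring]) while solid is left; crystals form when [ring] > cs3 (solubility = 1.00 mM, k = 0.260 /s)

**Two routes.** In the flask, starting material going to ring over starting material going to open dimer (forward step alone), a selectivity factor, reads 0.87 at 3.69 min and 2.2 at 12.0 min, and open dimer holds 43.0% at the end. The ring constant, run from 6.00 min to 12.0 min in the flask, gives 38.1%. A shorter time moves the answer: the neighbour flask read at 8.0 min, with the same amounts, shows 30.6%, below the forecast's 38%. For the neighbour flask left until 30 min, the constant run on from 12.0 min gives 53.4%, and that neighbour shows 51.8%.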